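The target in the teal flask of 0.54 M has stopped moving, so I want one number that tells me what each further charge or withdrawal is worth.

| setting | teal | blue | flask |
|---|---|---|---|
| starting material | 0.54 M | 0.81 M | 0.54 M |
| remark | the very flask that is asked about, followed so far | run made earlier |  |
| time |  |  | 50 min |

- teal (time / min: target / %, starting material / %): 10.0: 30.8, 39.9; 20.0: 26.9, 35.3; 30.0: 26.1, 34.4; 40.0: 26.3, 34.7; 50.0: 25.8, 33.7
- blue (time / min: target / %, starting material / %): 2.00: 37.7, 55.0; 4.00: 35.7, 49.4; 6.00: 33.4, 46.6; 8.00: 32.0, 42.0; 10.0: 29.6, 41.0

(each reading ± 0.5 percentage points)

- ash: at 50 min add starting material, 50.0% of the amount charged, then wait 25 min
- maple: change nothing and wait 25 min more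
- elm: at 50 min take out 90% of the target then present, then wait 25 min

- removed target is counted in
- additions bring no volume worth counting

* target, in percent of the starting material first charged, at 50 min
* what to do for the largest gain in target; "none" if nothing gains more than 2 percentage points (ash / maple / elm / none)
* target present, with what was taken out counted in, in percent of the starting material first charged, after ash
* target present, with what was taken out counted in, in percent of the starting material first charged, after maple

I look first for the crossing at which control passes from the clock to the balance. Target plus starting material sinks towards its level at the last teal reading, and between the first and last blue readings the gap to that level closes with a half-time of about 5.06 min. The teal readings from 30.0 min on, about 5.93 half-times out, are flat within the scatter of 0.5 percentage points. At 10.0 min the teal sum of 70.7% stands beside 70.6% in the blue run, despite charges of 0.54 M and 0.81 M, so I let percentages carry between these two charges.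

I therefore carry the equilibrium share of target, the fraction of the charged material standing as target once a flask is flat, 26.1%, which is thermodynamic control. That share is my figure for now and for maple. Ash gives 39.1%, a gain of 13 points. Elm removes 23.5%, the remainder divides again by the same share, and the count reaches 43.4%, so I commit to elm.

The weak link is whether the unseen material returns to target. A one-way drain of that half-time would have taken 93.5% of the starting material and target standing in the teal flask at 30.0 min by 50.0 min, yet starting material there reads 34.4% and then 33.7%. I read this as a balance, and the wait of 25 min spans about 4.94 half-times.

The forecast, made from the same runs, says 26% for now, 39% after ash, 26% after maple and elm as the best choice, noting that “reversibility of the hidden species is inferred, not shown”.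

The flask gives 26.2%, then 39.4% after ash and 26.1% after maple, and elm reaches 43.4%.

    starting material ⇌ target (K = 0.760, k = 0.773 min⁻¹)
    target ⇌ isomer of the product (K = 1.51, k = 0.137 min⁻¹)

The unseen material is the isomer of the product, 39.4% at 50.0 min, and its exchange with target, by this step alone, relaxes with a half-life of 3.04 min, short against 50 min. Held at 26.1%, the share puts the target left in the flask after elm at 20.0% of the first charge. The same share, applied to a neighbour flask charged at 0.14 M, meets a target of 26.2%.

The earlier runs and the new flask come from a simulation for an exercise.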